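**Retrosynthetic overview**
1. Target 16 ⇐ 5-chloro-dihydrobenzofuran 15 + (E)-propenyl boronate (Suzuki–Miyaura, last step).
2. 15 ⇐ bromo alcohol 14 by intramolecular copper-catalysed aryl C–O coupling (O1–C7a); this closes the dihydrofuran ring, the only ring formed (both benzene rings are bought).
3. 14 ⇐ aldol adduct 9; the acyl carbon is taken down to the C3 methyl group (LiBH4, tosylate, LiEt3BH).
4. 9 ⇐ arylacetyl imide 5 + 3,4,5-trimethoxybenzaldehyde 6; an Evans syn aldol makes the C2–C3 bond and sets both stereocentres.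
5. 5 ⇐ acid 2 (ring chlorination of 1) + (R)-4-benzyl-oxazolidinone 3.

Assumption: the SMILES is read as the (2R,3R)-trans isomer, and 1, 3, 6 and (E)-propenylboronic acid pinacol ester are taken as catalogue items.

**Route**

Step 1
Reactants: 1 2-(2-bromo-4-methoxyphenyl)acetic acid
Product: 2 2-(2-bromo-5-chloro-4-methoxyphenyl)acetic acid
Conditions: SO2Cl2 (1.1 equiv), AcOH, 25 °C
Reagents that add atoms: sulfuryl chloride, O=S(=O)(Cl)Cl
Why: Electrophilic aromatic chlorination, in which the methoxy group directs ortho and only C5 (also para to bromine) is open, since the other ortho position is wedged between OMe and Br.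

Step 2
Reactants: 2 2-(2-bromo-5-chloro-4-methoxyphenyl)acetic acid; 3 (R)-4-benzyl-1,3-oxazolidin-2-one
Product: 5 (R)-4-benzyl-3-[2-(2-bromo-5-chloro-4-methoxyphenyl)acetyl]-1,3-oxazolidin-2-one, via mixed pivalic anhydride 4 (not isolated)
Conditions: PivCl, Et3N, THF, −20 °C; then 3, LiCl, −20 → 25 °C
Reagents that add atoms: pivaloyl chloride, CC(C)(C)C(=O)Cl (its acyl group is kept only in 4)
Why: N-acylation of the oxazolidinone through the mixed anhydride, which avoids the ketene-prone arylacetyl chloride and is attacked at the less hindered arylacetyl carbonyl.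

Step 3
Reactants: 5 (R)-4-benzyl-3-[2-(2-bromo-5-chloro-4-methoxyphenyl)acetyl]-1,3-oxazolidin-2-one; 6 3,4,5-trimethoxybenzaldehyde
Product: 9 (R)-4-benzyl-3-[(2R,3R)-2-(2-bromo-5-chloro-4-methoxyphenyl)-3-hydroxy-3-(3,4,5-trimethoxyphenyl)propanoyl]-1,3-oxazolidin-2-one, via boron Z-enolate 7 (not isolated), via boron aldolate 8 (not isolated)
Conditions: Bu2BOTf (1.2 equiv), iPr2NEt (1.4 equiv), CH2Cl2, 0 °C; 6, −78 → 0 °C; then pH 7 buffer (KH2PO4/K2HPO4), MeOH, 30% H2O2, 0 °C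
Reagents that add atoms: dibutylboron triflate, CCCCB(CCCC)OS(=O)(=O)C(F)(F)F (its Bu2B group is kept only in 7 and 8)
Why: Evans syn aldol, in which soft enolisation gives the Z boron enolate and a closed Zimmerman–Traxler chair with the (R)-benzyl group shielding one enolate face forms the C–C bond and sets both new centres as (2R,3R) syn.

Step 4
Reactants: 9 (R)-4-benzyl-3-[(2R,3R)-2-(2-bromo-5-chloro-4-methoxyphenyl)-3-hydroxy-3-(3,4,5-trimethoxyphenyl)propanoyl]-1,3-oxazolidin-2-one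
Product: 10 (1R,2S)-2-(2-bromo-5-chloro-4-methoxyphenyl)-1-(3,4,5-trimethoxyphenyl)propane-1,3-diol
Conditions: LiBH4 (2 equiv), MeOH (2 equiv), THF, 0 °C
Reagents that add atoms: none
Why: Hydroxyl-assisted reductive cleavage of the exocyclic imide carbonyl releases the auxiliary and gives the 1,3-diol without touching either stereocentre (the C2 label becomes S only through CIP priorities).

Step 5
Reactants: 10 (1R,2S)-2-(2-bromo-5-chloro-4-methoxyphenyl)-1-(3,4,5-trimethoxyphenyl)propane-1,3-diol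
Product: 11 (2S,3R)-2-(2-bromo-5-chloro-4-methoxyphenyl)-3-hydroxy-3-(3,4,5-trimethoxyphenyl)propyl 4-methylbenzenesulfonate
Conditions: TsCl (1.1 equiv), pyridine, CH2Cl2, 0 °C
Reagents that add atoms: 4-toluenesulfonyl chloride, Cc1ccc(cc1)S(=O)(=O)Cl
Why: Selective sulfonylation, since the open primary hydroxyl reacts far faster than the flanked secondary benzylic one.

Step 6
Reactants: 11 (2S,3R)-2-(2-bromo-5-chloro-4-methoxyphenyl)-3-hydroxy-3-(3,4,5-trimethoxyphenyl)propyl 4-methylbenzenesulfonate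
Product: 12 (2S,3R)-2-(2-bromo-5-chloro-4-methoxyphenyl)-3-[(tert-butyldimethylsilyl)oxy]-3-(3,4,5-trimethoxyphenyl)propyl 4-methylbenzenesulfonate
Conditions: TBSOTf, 2,6-lutidine, CH2Cl2, −78 → 0 °C
Reagents that add atoms: tert-butyldimethylsilyl triflate, CC(C)(C)[Si](C)(C)OS(=O)(=O)C(F)(F)F
Why: Silyl ether formation masks the benzylic hydroxyl so that no alkoxide can cause oxetane closure or Grob fragmentation in the hydride step.

Step 7
Reactants: 12 (2S,3R)-2-(2-bromo-5-chloro-4-methoxyphenyl)-3-[(tert-butyldimethylsilyl)oxy]-3-(3,4,5-trimethoxyphenyl)propyl 4-methylbenzenesulfonate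
Product: 13 tert-butyl{[(1R,2R)-2-(2-bromo-5-chloro-4-methoxyphenyl)-1-(3,4,5-trimethoxyphenyl)propyl]oxy}dimethylsilane
Conditions: LiEt3BH (2.5 equiv), THF, 0 → 25 °C
Reagents that add atoms: none
Why: SN2 hydride displacement of the primary tosylate turns the former carboxyl carbon into the C3 methyl group while the aryl halides and silyl ether stay inert and the stereocentres are untouched (C2 becomes R only through CIP priorities).

Step 8
Reactants: 13 tert-butyl{[(1R,2R)-2-(2-bromo-5-chloro-4-methoxyphenyl)-1-(3,4,5-trimethoxyphenyl)propyl]oxy}dimethylsilane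
Product: 14 (1R,2R)-2-(2-bromo-5-chloro-4-methoxyphenyl)-1-(3,4,5-trimethoxyphenyl)propan-1-ol
Conditions: Bu4NF, THF, 25–40 °C
Reagents that add atoms: none
Why: Fluoride-driven desilylation frees the secondary alcohol under conditions that leave both stereocentres and both aryl halides alone.

Step 9
Reactants: 14 (1R,2R)-2-(2-bromo-5-chloro-4-methoxyphenyl)-1-(3,4,5-trimethoxyphenyl)propan-1-ol
Product: 15 (2R,3R)-5-chloro-6-methoxy-3-methyl-2-(3,4,5-trimethoxyphenyl)-2,3-dihydro-1-benzofuran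
Conditions: CuI (10 mol%), 3,4,7,8-tetramethyl-1,10-phenanthroline (20 mol%), Cs2CO3 (2 equiv), toluene, 110 °C, argon
Reagents that add atoms: none
Why: Intramolecular Ullmann-type C–O coupling under monovalent copper catalysis, where only the ortho bromide can close the five-membered ring, the chloride is inert, and the carbinol C–O bond is never broken, so the syn alcohol gives the trans-(2R,3R) ring with retention.

Step 10
Reactants: 15 (2R,3R)-5-chloro-6-methoxy-3-methyl-2-(3,4,5-trimethoxyphenyl)-2,3-dihydro-1-benzofuran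
Product: 16 (2R,3R)-6-methoxy-3-methyl-5-[(E)-prop-1-en-1-yl]-2-(3,4,5-trimethoxyphenyl)-2,3-dihydro-1-benzofuran
Conditions: (E)-propenyl-Bpin (1.5 equiv), Pd(OAc)2 (5 mol%), SPhos (10 mol%), K3PO4 (3 equiv), toluene/H2O (10:1), 100 °C
Reagents that add atoms: (E)-prop-1-enylboronic acid pinacol ester, C/C=C/B1OC(C)(C)C(C)(C)O1
Why: Suzuki–Miyaura coupling, in which the SPhos-ligated zerovalent palladium inserts into the electron-rich aryl chloride and the alkenyl group is transferred with retention of its E geometry.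

**Compound list**
1 | 2-(2-bromo-4-methoxyphenyl)acetic acid | COc1ccc(CC(=O)O)c(Br)c1 | starting material
2 | 2-(2-bromo-5-chloro-4-methoxyphenyl)acetic acid | COc1cc(Br)c(CC(=O)O)cc1Cl | intermediate
3 | (R)-4-benzyl-1,3-oxazolidin-2-one | O=C1N[C@H](Cc2ccccc2)CO1 | starting material
4 | 2-(2-bromo-5-chloro-4-methoxyphenyl)acetic pivalic anhydride (not isolated) | COc1cc(Br)c(CC(=O)OC(=O)C(C)(C)C)cc1Cl | intermediate
5 | (R)-4-benzyl-3-[2-(2-bromo-5-chloro-4-methoxyphenyl)acetyl]-1,3-oxazolidin-2-one | COc1cc(Br)c(CC(=O)N2[C@H](Cc3ccccc3)COC2=O)cc1Cl | intermediate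
6 | 3,4,5-trimethoxybenzaldehyde | COc1cc(C=O)cc(OC)c1OC | starting material
7 | (R)-4-benzyl-3-[(Z)-2-(2-bromo-5-chloro-4-methoxyphenyl)-1-[(dibutylboranyl)oxy]ethenyl]-1,3-oxazolidin-2-one (not isolated) | CCCCB(CCCC)O/C(=C\c1cc(Cl)c(OC)cc1Br)N1[C@H](Cc2ccccc2)COC1=O | intermediate
8 | (R)-4-benzyl-3-[(2R,3R)-2-(2-bromo-5-chloro-4-methoxyphenyl)-3-[(dibutylboranyl)oxy]-3-(3,4,5-trimethoxyphenyl)propanoyl]-1,3-oxazolidin-2-one (not isolated) | O=C(N1[C@H](Cc2ccccc2)COC1=O)[C@H](c1cc(Cl)c(OC)cc1Br)[C@@H](OB(CCCC)CCCC)c1cc(OC)c(OC)c(OC)c1 | intermediate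
9 | (R)-4-benzyl-3-[(2R,3R)-2-(2-bromo-5-chloro-4-methoxyphenyl)-3-hydroxy-3-(3,4,5-trimethoxyphenyl)propanoyl]-1,3-oxazolidin-2-one | O=C(N1[C@H](Cc2ccccc2)COC1=O)[C@H](c1cc(Cl)c(OC)cc1Br)[C@@H](O)c1cc(OC)c(OC)c(OC)c1 | intermediate
10 | (1R,2S)-2-(2-bromo-5-chloro-4-methoxyphenyl)-1-(3,4,5-trimethoxyphenyl)propane-1,3-diol | OC[C@H](c1cc(Cl)c(OC)cc1Br)[C@@H](O)c1cc(OC)c(OC)c(OC)c1 | intermediate
11 | (2S,3R)-2-(2-bromo-5-chloro-4-methoxyphenyl)-3-hydroxy-3-(3,4,5-trimethoxyphenyl)propyl 4-methylbenzenesulfonate | Cc1ccc(cc1)S(=O)(=O)OC[C@H](c1cc(Cl)c(OC)cc1Br)[C@@H](O)c1cc(OC)c(OC)c(OC)c1 | intermediate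
12 | (2S,3R)-2-(2-bromo-5-chloro-4-methoxyphenyl)-3-[(tert-butyldimethylsilyl)oxy]-3-(3,4,5-trimethoxyphenyl)propyl 4-methylbenzenesulfonate | Cc1ccc(cc1)S(=O)(=O)OC[C@H](c1cc(Cl)c(OC)cc1Br)[C@@H](O[Si](C)(C)C(C)(C)C)c1cc(OC)c(OC)c(OC)c1 | intermediate
13 | tert-butyl{[(1R,2R)-2-(2-bromo-5-chloro-4-methoxyphenyl)-1-(3,4,5-trimethoxyphenyl)propyl]oxy}dimethylsilane | C[C@H](c1cc(Cl)c(OC)cc1Br)[C@@H](O[Si](C)(C)C(C)(C)C)c1cc(OC)c(OC)c(OC)c1 | intermediate
14 | (1R,2R)-2-(2-bromo-5-chloro-4-methoxyphenyl)-1-(3,4,5-trimethoxyphenyl)propan-1-ol | C[C@H](c1cc(Cl)c(OC)cc1Br)[C@@H](O)c1cc(OC)c(OC)c(OC)c1 | intermediate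
15 | (2R,3R)-5-chloro-6-methoxy-3-methyl-2-(3,4,5-trimethoxyphenyl)-2,3-dihydro-1-benzofuran | Clc1cc2c(cc1OC)O[C@@H](c1cc(OC)c(OC)c(OC)c1)[C@@H]2C | intermediate
16 | (2R,3R)-6-methoxy-3-methyl-5-[(E)-prop-1-en-1-yl]-2-(3,4,5-trimethoxyphenyl)-2,3-dihydro-1-benzofuran | C/C=C/c1cc2c(cc1OC)O[C@@H](c1cc(OC)c(OC)c(OC)c1)[C@@H]2C | target

**Summary**
Total step count: 10. Longest linear sequence: 10 steps (1 → 16).

Steps most likely to fail:

Step 3 (aldol of a hindered ortho-bromoarylacetyl imide; conversion, dr or retro-aldol on work-up). The fallback sets out from 2 and comes back at 10. Acid 2 is coupled (EDC·HCl, DMAP, CH2Cl2) with (R)-4-benzyl-1,3-thiazolidine-2-thione to give (R)-4-benzyl-3-[2-(2-bromo-5-chloro-4-methoxyphenyl)acetyl]-1,3-thiazolidine-2-thione F1. A TiCl4/iPr2NEt/N-methylpyrrolidinone-mediated aldol addition of F1 to 6 (CH2Cl2, 0 °C, Evans-syn sense) gives (R)-4-benzyl-3-[(2R,3R)-2-(2-bromo-5-chloro-4-methoxyphenyl)-3-hydroxy-3-(3,4,5-trimethoxyphenyl)propanoyl]-1,3-thiazolidine-2-thione F2. NaBH4 (THF/EtOH, 0 °C) then removes the more labile thione auxiliary and gives diol 10.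

Step 7 (hydride displacement at a β-branched tosylate; E2 elimination or slow reaction). The fallback sets out from 12 and comes back at 13. Finkelstein exchange (NaI, butan-2-one, 80 °C) gives tert-butyl{[(1R,2R)-2-(2-bromo-5-chloro-4-methoxyphenyl)-3-iodo-1-(3,4,5-trimethoxyphenyl)propyl]oxy}dimethylsilane F3. Zinc dust in AcOH/THF at 25 °C then reduces the C–I bond by electron transfer and protonation to 13, with no basic hydride present.

Step 9 (copper-catalysed closure with a hindered secondary alcohol; low conversion or oxidation of the alcohol). The fallback sets out from 14 and comes back at 15, and forms the ring bond at the benzylic carbon instead of the aryl carbon. Miyaura borylation of the bromide only (B2pin2, Pd(dppf)Cl2, KOAc, dioxane, 90 °C) gives (1R,2R)-2-[5-chloro-4-methoxy-2-(4,4,5,5-tetramethyl-1,3,2-dioxaborolan-2-yl)phenyl]-1-(3,4,5-trimethoxyphenyl)propan-1-ol F4. Oxidation (NaBO3·4H2O, THF/H2O, 25 °C) gives 4-chloro-2-[(1R,2R)-1-hydroxy-1-(3,4,5-trimethoxyphenyl)propan-2-yl]-5-methoxyphenol F5. BF3·OEt2 (CH2Cl2, −20 °C) then ionises the benzylic alcohol and the phenol closes anti to the C3 methyl group to give trans 15. C3 keeps its configuration, but C2 is reset under steric and thermodynamic control, so the dr must be checked.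

**Further compounds**
F1 | step 3 | (R)-4-benzyl-3-[2-(2-bromo-5-chloro-4-methoxyphenyl)acetyl]-1,3-thiazolidine-2-thione | COc1cc(Br)c(CC(=O)N2[C@H](Cc3ccccc3)CSC2=S)cc1Cl
F2 | step 3 | (R)-4-benzyl-3-[(2R,3R)-2-(2-bromo-5-chloro-4-methoxyphenyl)-3-hydroxy-3-(3,4,5-trimethoxyphenyl)propanoyl]-1,3-thiazolidine-2-thione | O=C(N1[C@H](Cc2ccccc2)CSC1=S)[C@H](c1cc(Cl)c(OC)cc1Br)[C@@H](O)c1cc(OC)c(OC)c(OC)c1
F3 | step 7 | tert-butyl{[(1R,2R)-2-(2-bromo-5-chloro-4-methoxyphenyl)-3-iodo-1-(3,4,5-trimethoxyphenyl)propyl]oxy}dimethylsilane | IC[C@H](c1cc(Cl)c(OC)cc1Br)[C@@H](O[Si](C)(C)C(C)(C)C)c1cc(OC)c(OC)c(OC)c1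
F4 | step 9 | (1R,2R)-2-[5-chloro-4-methoxy-2-(4,4,5,5-tetramethyl-1,3,2-dioxaborolan-2-yl)phenyl]-1-(3,4,5-trimethoxyphenyl)propan-1-ol | C[C@H](c1cc(Cl)c(OC)cc1B1OC(C)(C)C(C)(C)O1)[C@@H](O)c1cc(OC)c(OC)c(OC)c1
F5 | step 9 | 4-chloro-2-[(1R,2R)-1-hydroxy-1-(3,4,5-trimethoxyphenyl)propan-2-yl]-5-methoxyphenol | C[C@H](c1cc(Cl)c(OC)cc1O)[C@@H](O)c1cc(OC)c(OC)c(OC)c1
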